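The seven-membered oxepine is disconnected at its CH2–CH(O) bond. Two features are used: the CH2 carbon on C3 is allylic to the chromone C2=C3 bond, and the O–CH carbon and the peroxide-bearing CMe2 carbon are the two carbons of an aryl enol ether (2′-O–CH=CMe2) on ring B. An enantioselective palladium-ene (allyl-Heck) cyclisation of a 3-(acetoxymethyl)flavone closes the oxepine, sets the (S) centre and leaves an isopropenyl group, which cobalt-catalysed hydroperoxysilylation converts into the tertiary hydroperoxide. The allylic acetate arises from a 3-aroylchroman-4-one, whose temporary pyranone ring is exchanged for the flavone ring.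

Key step: step 11

Remark: 5,7-dihydroxychroman-4-one (1) is taken as a catalogue compound, and the antipode of the phosphoramidite that delivers the (S) centre in step 11 is to be fixed by experiment.

In the names below, "oxepinoflavone" means a flavone whose C3 and 2′-oxygen are linked as C3–CH2–CH(R)–O–C2′.

Step 1
Reactants: 1 5,7-dihydroxychroman-4-one
Product: 2 5-hydroxy-7-methoxychroman-4-one
Conditions: MeI (1.05 equiv), K2CO3 (1.1 equiv), acetone, rt
Reagents that add atoms: iodomethane, CI
Why: Williamson etherification should take only the 7-OH, because the 5-OH is tied up in a hydrogen bond to the C4 carbonyl and is far less acidic and nucleophilic.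

Step 2
Reactants: 2 5-hydroxy-7-methoxychroman-4-one
Product: 3 5-hydroxy-6-iodo-7-methoxychroman-4-one
Conditions: BnMe3N·ICl2 (1.0 equiv), CaCO3, CH2Cl2/MeOH (5:2), rt
Reagents that add atoms: benzyltrimethylammonium dichloroiodate, C[N+](C)(C)Cc1ccccc1.Cl[I-]Cl
Why: electrophilic aromatic iodination of the phloroglucinol-type ring should go ortho to the chelated 5-OH (C6), the position this reagent favours in 5-hydroxy-7-alkoxy benzopyranones.

Step 3
Reactants: 4 3-methylbut-1-yne
Product: 5 4,4,5,5-tetramethyl-2-[(E)-3-methylbut-1-enyl]-1,3,2-dioxaborolane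
Conditions: HBpin (1.05 equiv), Cp2Zr(H)Cl (5 mol %), Et3N (10 mol %), neat, 60 °C
Reagents that add atoms: pinacolborane, CC1(C)OBOC1(C)C
Why: zirconocene hydride-catalysed hydroboration adds H–B syn and anti-Markovnikov to the terminal alkyne, which fixes the E geometry.

Step 4
Reactants: 3 5-hydroxy-6-iodo-7-methoxychroman-4-one; 5 4,4,5,5-tetramethyl-2-[(E)-3-methylbut-1-enyl]-1,3,2-dioxaborolane
Product: 6 5-hydroxy-7-methoxy-6-[(E)-3-methylbut-1-enyl]chroman-4-one
Conditions: Pd(OAc)2 (3 mol %), SPhos (6 mol %), K3PO4, THF/H2O (10:1), 40 °C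
Reagents that add atoms: none
Why: Suzuki–Miyaura coupling keeps the E geometry, and the biaryl phosphine should couple the doubly ortho-substituted iodide at a temperature low enough to avoid base-induced opening of the chromanone, which would scramble C6 and C8.

Step 5
Reactants: 6 5-hydroxy-7-methoxy-6-[(E)-3-methylbut-1-enyl]chroman-4-one
Product: 7 7-methoxy-6-[(E)-3-methylbut-1-enyl]-5-(triisopropylsilyloxy)chroman-4-one
Conditions: TIPSOTf (1.5 equiv), 2,6-lutidine (2.5 equiv), CH2Cl2, 0 °C to rt
Reagents that add atoms: triisopropylsilyl trifluoromethanesulfonate, CC(C)[Si](C(C)C)(C(C)C)OS(=O)(=O)C(F)(F)F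
Why: the silyl triflate should silylate the hindered, hydrogen-bonded phenol, and the ether blocks the 5-oxygen so that only O1 can re-close the pyranone in step 9 (6- versus 8-alkenyl regiocontrol).

Step 6
Reactants: 8 methyl 2,4-dihydroxybenzoate; 9 3-chloro-2-methylprop-1-ene
Product: 10 methyl 2-hydroxy-4-(2-methylallyloxy)benzoate
Conditions: 9 (1.1 equiv), K2CO3 (1.2 equiv), KI (0.1 equiv), acetone, reflux
Reagents that add atoms: none
Why: Williamson etherification should take only the 4-OH, because the 2-OH is hydrogen-bonded to the ester carbonyl and is much less nucleophilic under these mild conditions.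

Step 7
Reactants: 10 methyl 2-hydroxy-4-(2-methylallyloxy)benzoate; 9 3-chloro-2-methylprop-1-ene
Product: 12 2,4-bis(2-methylallyloxy)benzoic acid, via methyl ester 11 (not isolated)
Conditions: 9 (1.5 equiv), K2CO3 (2 equiv), KI (cat.), DMF, 70 °C; then NaOH, MeOH/H2O, 60 °C; HCl to pH 2
Reagents that add atoms: sodium hydroxide, [Na+].[OH-]
Why: the more forcing Williamson conditions alkylate the chelated 2-OH, and saponification of the methyl ester then frees the acid while leaving the two robust methallyl ethers, the 2-ether carrying the future oxepine CH and CMe2 carbons.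

Step 8
Reactants: 12 2,4-bis(2-methylallyloxy)benzoic acid; 7 7-methoxy-6-[(E)-3-methylbut-1-enyl]-5-(triisopropylsilyloxy)chroman-4-one
Product: 14 3-[2,4-bis(2-methylallyloxy)benzoyl]-7-methoxy-6-[(E)-3-methylbut-1-enyl]-5-(triisopropylsilyloxy)chroman-4-one, via acid chloride 13 (not isolated)
Conditions: 12, (COCl)2 (1.2 equiv), DMF (cat.), CH2Cl2, 0 °C to rt, evaporate; 7, LiN(SiMe3)2 (2.2 equiv), THF, −78 °C, then 13, −78 to −30 °C; aq. NH4Cl
Reagents that add atoms: none
Why: Claisen-type C-acylation of the chromanone lithium enolate by the acid chloride, in which the second equivalent of base deprotonates the β-diketone as it forms and the low temperature holds back β-elimination of the ring oxygen and silyl migration.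

Step 9
Reactants: 14 3-[2,4-bis(2-methylallyloxy)benzoyl]-7-methoxy-6-[(E)-3-methylbut-1-enyl]-5-(triisopropylsilyloxy)chroman-4-one
Product: 15 {2-[2,4-bis(2-methylallyloxy)phenyl]-7-methoxy-6-[(E)-3-methylbut-1-enyl]-4-oxo-5-(triisopropylsilyloxy)-4H-chromen-3-yl}methyl acetate
Conditions: NaOAc (3 equiv), AcOH, 90 °C
Reagents that add atoms: acetic acid, CC(O)=O
Why: Proposed new method: acetate deprotonates the β-diketone, the enolate expels the ring oxygen (retro-oxa-Michael, E1cB) to give a 2-methylene-1,3-diketone and the O1 phenol, acetate adds to the methylene carbon and the phenol condenses with the aroyl ketone to the aromatic pyranone, which makes the sequence irreversible and regiodefined because the 5-oxygen is silylated; the closest known reaction types are the base-induced ring opening of chroman-4-ones and the Baker–Venkataraman-type cyclodehydration of o-hydroxyaryl 1,3-diketones to flavones.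

Step 10
Reactants: 15 {2-[2,4-bis(2-methylallyloxy)phenyl]-7-methoxy-6-[(E)-3-methylbut-1-enyl]-4-oxo-5-(triisopropylsilyloxy)-4H-chromen-3-yl}methyl acetate
Product: 16 {7-methoxy-6-[(E)-3-methylbut-1-enyl]-2-[2,4-bis(2-methylprop-1-enyloxy)phenyl]-4-oxo-5-(triisopropylsilyloxy)-4H-chromen-3-yl}methyl acetate
Conditions: RuHCl(CO)(PPh3)3 (5 mol %), toluene, 90 °C
Reagents that add atoms: none
Why: ruthenium hydride-catalysed alkene migration (allyl ether to enol ether isomerisation) should move both terminal 1,1-disubstituted double bonds into conjugation with oxygen, while the internal conjugated C6 alkene and the allylic acetate stay untouched.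

Step 11
Reactants: 16 {7-methoxy-6-[(E)-3-methylbut-1-enyl]-2-[2,4-bis(2-methylprop-1-enyloxy)phenyl]-4-oxo-5-(triisopropylsilyloxy)-4H-chromen-3-yl}methyl acetate
Product: 18 (S)-isopropenyl oxepinoflavone 4′-phenol 5-O-TIPS ether, via 4′-enol ether 17 (not isolated)
Conditions: Pd(dba)2 (5 mol %), BINOL-derived phosphoramidite of bis(1-phenylethyl)amine (12 mol %; axis and both centres of like configuration; the ligand antipode that gives (S)-17), Li2CO3 (1.5 equiv), DMA, 60 °C; then 1 M HCl, THF, rt to 40 °C
Reagents that add atoms: none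
Why: Proposed new method: zerovalent palladium ionises the allylic acetate of 16 (a 2-acylallyl acetate built on the chromone C2=C3–CH2 unit) to an allyl complex, whose CH2 terminus and the metal add across the 2′-O–CH=CMe2 double bond (migratory insertion, carbon to the oxygen-bearing CH, palladium to CMe2), and β-hydride elimination into a methyl group gives the isopropenyl group and returns the catalyst. The closest known reaction types are the racemic palladium-ene cyclisation of allylic acetates onto tethered alkenes and the enantioselective Mizoroki–Heck reaction of benzylic electrophiles with enol ethers under chiral phosphoramidite ligands; the proposal joins them in an intramolecular, enantioselective form. The oxepine closes in the 7-exo-trig mode across the biaryl-like C2–C1′ axis, which holds the two reacting carbons close. The new stereocentre is set in the insertion step by the chiral monodentate phosphoramidite on palladium, which selects the face of the enol ether. The step needs site selectivity (only the ortho 2′-enol ether can reach the CH2 terminus, the para 4′-enol ether and the silylated 5-oxygen cannot), regioselectivity (sterics and enol-ether polarity both send carbon to CH) and elimination away from the new methine (six methyl hydrogens against one hindered C–H). Aqueous acid in the work-up then hydrolyses the remaining 4′-enol ether of 17 to the phenol without touching the allylic aryl ether.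

Step 12
Reactants: 18 (S)-isopropenyl oxepinoflavone 4′-phenol 5-O-TIPS ether
Product: 19 (S)-oxepinoflavone triethylsilyl peroxide
Conditions: Co(thd)2 (10 mol %; thd = 2,2,6,6-tetramethylheptane-3,5-dionate), Et3SiH (2.5 equiv), O2 (1 atm), 1,2-dichloroethane, rt
Reagents that add atoms: dioxygen, O=O; triethylsilane, CC[SiH](CC)CC
Why: Isayama–Mukaiyama hydroperoxysilylation, in which hydrogen-atom transfer from a cobalt hydride to the CH2 end of the 1,1-disubstituted alkene gives the tertiary radical that O2 traps and the silane caps, while the twisted 1,2-disubstituted C6 alkene should react more slowly and the stereocentre is not involved.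

Step 13
Reactants: 19 (S)-oxepinoflavone triethylsilyl peroxide
Product: 20 CNP0171472.1
Conditions: Bu4NF (2.5 equiv), AcOH (3 equiv), THF, 0 °C
Reagents that add atoms: none
Why: fluoride cleaves both O–Si bonds (silyl peroxide and aryl silyl ether) under acetic acid buffering, which should spare the hydroperoxide, the allylic aryl ether and the stereocentre.

Compound list
1 | 5,7-dihydroxychroman-4-one | O=C1CCOc2cc(O)cc(O)c12 | starting material
2 | 5-hydroxy-7-methoxychroman-4-one | O=C1CCOc2cc(OC)cc(O)c12 | intermediate
3 | 5-hydroxy-6-iodo-7-methoxychroman-4-one | O=C1CCOc2cc(OC)c(I)c(O)c12 | intermediate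
4 | 3-methylbut-1-yne | CC(C)C#C | starting material
5 | 4,4,5,5-tetramethyl-2-[(E)-3-methylbut-1-enyl]-1,3,2-dioxaborolane | CC(C)/C=C/B1OC(C)(C)C(C)(C)O1 | intermediate
6 | 5-hydroxy-7-methoxy-6-[(E)-3-methylbut-1-enyl]chroman-4-one | O=C1CCOc2cc(OC)c(/C=C/C(C)C)c(O)c12 | intermediate
7 | 7-methoxy-6-[(E)-3-methylbut-1-enyl]-5-(triisopropylsilyloxy)chroman-4-one | O=C1CCOc2cc(OC)c(/C=C/C(C)C)c(O[Si](C(C)C)(C(C)C)C(C)C)c12 | intermediate
8 | methyl 2,4-dihydroxybenzoate | COC(=O)c1ccc(O)cc1O | starting material
9 | 3-chloro-2-methylprop-1-ene (methallyl chloride) | CC(=C)CCl | starting material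
10 | methyl 2-hydroxy-4-(2-methylallyloxy)benzoate | COC(=O)c1ccc(OCC(C)=C)cc1O | intermediate
11 | methyl 2,4-bis(2-methylallyloxy)benzoate (not isolated) | COC(=O)c1ccc(OCC(C)=C)cc1OCC(C)=C | intermediate
12 | 2,4-bis(2-methylallyloxy)benzoic acid | OC(=O)c1ccc(OCC(C)=C)cc1OCC(C)=C | intermediate
13 | 2,4-bis(2-methylallyloxy)benzoyl chloride (not isolated) | O=C(Cl)c1ccc(OCC(C)=C)cc1OCC(C)=C | intermediate
14 | 3-[2,4-bis(2-methylallyloxy)benzoyl]-7-methoxy-6-[(E)-3-methylbut-1-enyl]-5-(triisopropylsilyloxy)chroman-4-one (racemic at C3, largely enolised) | O=C1C(C(=O)c3ccc(OCC(C)=C)cc3OCC(C)=C)COc2cc(OC)c(/C=C/C(C)C)c(O[Si](C(C)C)(C(C)C)C(C)C)c12 | intermediate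
15 | {2-[2,4-bis(2-methylallyloxy)phenyl]-7-methoxy-6-[(E)-3-methylbut-1-enyl]-4-oxo-5-(triisopropylsilyloxy)-4H-chromen-3-yl}methyl acetate | CC(=O)OCc1c(-c3ccc(OCC(C)=C)cc3OCC(C)=C)oc2cc(OC)c(/C=C/C(C)C)c(O[Si](C(C)C)(C(C)C)C(C)C)c2c1=O | intermediate
16 | {7-methoxy-6-[(E)-3-methylbut-1-enyl]-2-[2,4-bis(2-methylprop-1-enyloxy)phenyl]-4-oxo-5-(triisopropylsilyloxy)-4H-chromen-3-yl}methyl acetate | CC(=O)OCc1c(-c3ccc(OC=C(C)C)cc3OC=C(C)C)oc2cc(OC)c(/C=C/C(C)C)c(O[Si](C(C)C)(C(C)C)C(C)C)c2c1=O | intermediate
17 | oxepinoflavone, bridge CH (S) bearing prop-1-en-2-yl; 7-OMe, 6-[(E)-3-methylbut-1-enyl], 5-O-TIPS, 4′-O-(2-methylprop-1-enyl) (not isolated) | COc1cc2oc3c(c(=O)c2c(O[Si](C(C)C)(C(C)C)C(C)C)c1/C=C/C(C)C)C[C@@H](C(C)=C)Oc1cc(OC=C(C)C)ccc1-3 | intermediate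
18 | oxepinoflavone, bridge CH (S) bearing prop-1-en-2-yl; 7-OMe, 6-[(E)-3-methylbut-1-enyl], 5-O-TIPS, 4′-OH | COc1cc2oc3c(c(=O)c2c(O[Si](C(C)C)(C(C)C)C(C)C)c1/C=C/C(C)C)C[C@@H](C(C)=C)Oc1cc(O)ccc1-3 | intermediate
19 | oxepinoflavone, bridge CH (S) bearing 2-(triethylsilylperoxy)propan-2-yl; 7-OMe, 6-[(E)-3-methylbut-1-enyl], 5-O-TIPS, 4′-OH | COc1cc2oc3c(c(=O)c2c(O[Si](C(C)C)(C(C)C)C(C)C)c1/C=C/C(C)C)C[C@@H](C(C)(C)OO[Si](CC)(CC)CC)Oc1cc(O)ccc1-3 | intermediate
20 | CNP0171472.1: oxepinoflavone, bridge CH (S) bearing 2-hydroperoxypropan-2-yl; 5,4′-dihydroxy, 7-methoxy, 6-[(E)-3-methylbut-1-enyl] | COc1cc2oc3c(c(=O)c2c(O)c1/C=C/C(C)C)C[C@@H](C(C)(C)OO)Oc1cc(O)ccc1-3 | target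

Total step count: 13. Longest linear sequence: 10 steps (steps 1, 2, 4, 5, 8, 9, 10, 11, 12, 13).

Steps most likely to fail

1. Step 11 (key step, proposed new method). The hindered trisubstituted enol ether may insert too slowly, so that the allyl-palladium intermediate is consumed in other ways. β-Hydride elimination may also run toward the new methine and erase the stereocentre as a tetrasubstituted enol ether, and the ligand may discriminate the two alkene faces poorly. Fallback (known chemistry, stereocentre obtained by resolution instead of catalyst control): setting out from 16, the ring closure is run as the thermal racemic palladium-ene cyclisation with an achiral catalyst (Pd(PPh3)4, Li2CO3, DMA, 80 °C) to give the racemic 4′-enol ether F1. The same acidic work-up converts it to the racemic isopropenyl oxepinoflavone F2, which is separated by preparative HPLC on a chiral stationary phase (amylose tris(3,5-dimethylphenylcarbamate)). The (S)-enantiomer re-enters the route as 18.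

2. Step 9 (proposed new method). The transient 2-methylene-1,3-diketone may dimerise by hetero-Diels–Alder reaction, or the electrophilic CH2 carbon may be captured by the neighbouring 2′-ether oxygen with loss of the methallyl group (closure of a six-membered pyran) before the pyranone closes. Fallback (known operations, one at a time): setting out from 14, dimethylamine (THF, rt) opens the chromanone by elimination and conjugate addition to the open-chain Mannich base F3. Warming in AcOH closes the pyranone by cyclodehydration of the o-hydroxyaryl 1,3-diketone to the 3-(dimethylaminomethyl)flavone F4. MeI gives the trimethylammonium iodide F5, and KOAc in DMF displaces trimethylamine to return to the route at 15.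

3. Step 12. Hydrogen-atom transfer may also reach the C6 styrene-type double bond (a second peroxidation), and the free 4′-phenol may interfere with the radical chain. Fallback (ionic instead of radical Markovnikov peroxidation): setting out from 18, peroxymercuration (Hg(OAc)2, H2O2, THF/CH2Cl2, 0 °C) should be selective for the unhindered 1,1-disubstituted alkene and gives the acetoxymercurio hydroperoxide F6. NaBH4 in aqueous NaOH at 0 °C removes mercury to give the 5-O-TIPS hydroperoxide F7, and Bu4NF/AcOH then removes the silyl ether, so the route is re-joined at 20.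

Further compounds
F1 | step 11 | racemic 4′-enol ether (racemic 17) | COc1cc2oc3c(c(=O)c2c(O[Si](C(C)C)(C(C)C)C(C)C)c1/C=C/C(C)C)CC(C(C)=C)Oc1cc(OC=C(C)C)ccc1-3
F2 | step 11 | racemic isopropenyl oxepinoflavone (racemic 18) | COc1cc2oc3c(c(=O)c2c(O[Si](C(C)C)(C(C)C)C(C)C)c1/C=C/C(C)C)CC(C(C)=C)Oc1cc(O)ccc1-3
F3 | step 9 | open-chain Mannich base: 2-[(dimethylamino)methyl]-1-[2,4-bis(2-methylallyloxy)phenyl]-3-{2-hydroxy-4-methoxy-5-[(E)-3-methylbut-1-enyl]-6-(triisopropylsilyloxy)phenyl}propane-1,3-dione (hydroxyl para to the alkenyl group; racemic) | CN(C)CC(C(=O)c1ccc(OCC(C)=C)cc1OCC(C)=C)C(=O)c1c(O)cc(OC)c(/C=C/C(C)C)c1O[Si](C(C)C)(C(C)C)C(C)C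
F4 | step 9 | 3-(dimethylaminomethyl)flavone analogue of 15 | CN(C)Cc1c(-c3ccc(OCC(C)=C)cc3OCC(C)=C)oc2cc(OC)c(/C=C/C(C)C)c(O[Si](C(C)C)(C(C)C)C(C)C)c2c1=O
F5 | step 9 | trimethylammonium iodide of F4 | C[N+](C)(C)Cc1c(-c3ccc(OCC(C)=C)cc3OCC(C)=C)oc2cc(OC)c(/C=C/C(C)C)c(O[Si](C(C)C)(C(C)C)C(C)C)c2c1=O.[I-]
F6 | step 12 | acetoxymercurio hydroperoxide from 18 (new carbinol centre undefined) | COc1cc2oc3c(c(=O)c2c(O[Si](C(C)C)(C(C)C)C(C)C)c1/C=C/C(C)C)C[C@@H](C(C)(C[Hg]OC(C)=O)OO)Oc1cc(O)ccc1-3
F7 | step 12 | 5-O-TIPS ether of 20 | COc1cc2oc3c(c(=O)c2c(O[Si](C(C)C)(C(C)C)C(C)C)c1/C=C/C(C)C)C[C@@H](C(C)(C)OO)Oc1cc(O)ccc1-3
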